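The ten-membered carbocycle C1–C10 holds a carbonyl-level carbon (hemiketal C1), two methylenes (C2, C3) and then C4–C5. This is the pattern of a γ,δ-unsaturated ketone, so the route cuts C2–C3 by a retro-Claisen. The butenolide ring (C6, C7, C11, C12, O) is carried as a 2-silylfuran. The precursor is a furan-fused eight-membered cyclic enol ether (C1, O, C5–C10) with an exocyclic C1=C2 methylene and an isopropenyl group (C4=C3) on C5. Heating trades the ring O–C5 bond for C2–C3 and gives the cyclodecenone in one operation. Photooxygenation and an acid-induced allylic transposition then install the oxolane bridge and the ylidene lactone.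

Key step: step 13

Remark on numbering: germacrane numbers are used throughout. C1 is the hemiketal carbon, C2/C3 the methylenes, C4 the methyl-bearing ether carbon and C5 the vinylic CH. C6/C7 are the lactone γ/β carbons, C8 the acyloxy CH, C9 the CH2 and C10 the methyl-bearing CH. C11/C12 are the lactone α carbon and carbonyl, and C13 the acetoxymethyl carbon.
Remark on C10: in bromo alcohol 6 the CH2Br carbon becomes C9 and the CH2OH carbon becomes C1. With this mapping the (S)-enantiomer gives (10R); the opposite mapping or enantiomer would give the C10 epimer.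
Remark on open centres: C5 (compounds 16–21) and C6 (25) are carried as epimer mixtures and written without descriptor, because both become sp2 later.
Remark on the silyl group: C12 carries SiEt3. It arrives by an intramolecular O-to-C shift, so its position is unambiguous, and it resists protodesilylation better than a smaller silyl group.

Step 1
Reactants: 1 furan-3,4-diyldimethanol
Product: 2 3,4-bis[(triethylsilyloxy)methyl]furan
Conditions: TESCl (2.3 equiv), imidazole, CH2Cl2, 0 °C to rt
Reagents that add atoms: chlorotriethylsilane, CC[Si](Cl)(CC)CC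
Why: Routine silyl ether formation on two unhindered primary alcohols keeps the furan symmetric and places on oxygen the silyl group that step 2 moves to carbon.

Step 2
Reactants: 2 3,4-bis[(triethylsilyloxy)methyl]furan
Product: 4 3-[(tert-butyldimethylsilyloxy)methyl]-2-(triethylsilyl)-4-[(triethylsilyloxy)methyl]furan, via lithium alkoxide 3 (not isolated)
Conditions: n-BuLi (1.05 equiv), HMPA, THF, −78 to −20 °C; then TBSCl, −20 °C to rt
Reagents that add atoms: tert-butyldimethylsilyl chloride, CC(C)(C)[Si](C)(C)Cl
Why: In this retro-Brook (1,4 O-to-C silyl) migration the two α-positions of 2 are equivalent and the α-lithiofuran attacks the silicon of the neighbouring CH2OSiEt3 arm through a five-membered transition state, so silicon ends on C12 next to the arm that becomes C13, and the freed alkoxide is capped in the same flask as the sturdier TBS ether.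

Step 3
Reactants: 4 3-[(tert-butyldimethylsilyloxy)methyl]-2-(triethylsilyl)-4-[(triethylsilyloxy)methyl]furan
Product: 5 4-[(tert-butyldimethylsilyloxy)methyl]-5-(triethylsilyl)furan-3-carbaldehyde
Conditions: (COCl)2, DMSO, CH2Cl2, −78 to −30 °C; Et3N, −78 °C to rt
Reagents that add atoms: none
Why: In this Swern oxidation run directly on a silyl ether, the chlorosulfonium salt cleaves the labile primary O–SiEt3 bond and oxidises that carbon (C8) to the aldehyde, while the O–TBS and furan C–Si bonds are inert to it.

Step 4
Reactants: 6 (S)-3-bromo-2-methylpropan-1-ol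
Product: 7 (S)-(3-bromo-2-methylpropoxy)triethylsilane
Conditions: TESCl, imidazole, CH2Cl2, 0 °C
Reagents that add atoms: chlorotriethylsilane, CC[Si](Cl)(CC)CC
Why: Routine silyl ether formation leaves the stereocentre (future C10) untouched.

Step 5
Reactants: 7 (S)-(3-bromo-2-methylpropoxy)triethylsilane; 5 furan aldehyde
Product: 9 (3R)-1-[4-(TBSOCH2)-5-(SiEt3)furan-3-yl]-3-methyl-4-(triethylsilyloxy)butan-1-ol (both C8 epimers), via Grignard reagent 8 (not isolated)
Conditions: Mg, I2 (trace), THF, rt to 40 °C; then 5, −78 to 0 °C; aq NH4Cl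
Reagents that add atoms: none
Why: Grignard formation and 1,2-addition to an aromatic aldehyde form C8–C9, and the lack of induction from the remote C10 centre does not matter because step 6 removes the C8 centre.

Step 6
Reactants: 9 C8 carbinol mixture
Product: 10 (3R)-1-[4-(TBSOCH2)-5-(SiEt3)furan-3-yl]-3-methyl-4-(triethylsilyloxy)butan-1-one
Conditions: Dess–Martin periodinane, pyridine, CH2Cl2, 0 °C to rt
Reagents that add atoms: none
Why: Dess–Martin oxidation of a secondary furyl carbinol under buffered conditions spares the silyl ethers, and C10 is β to the new ketone and cannot epimerise.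

Step 7
Reactants: 10 furyl ketone
Product: 11 (1S,3R)-1-[4-(TBSOCH2)-5-(SiEt3)furan-3-yl]-3-methyl-4-(triethylsilyloxy)butan-1-ol
Conditions: (R)-1-methyl-3,3-diphenyltetrahydro-1H,3H-pyrrolo[1,2-c][1,3,2]oxazaborole ((R)-Me-CBS, 0.2 equiv), BH3·SMe2, THF, −30 °C; MeOH
Reagents that add atoms: none
Why: In this Corey–Bakshi–Shibata reduction the substituted furyl group is the large and the CH2 chain the small substituent, so the (R)-catalyst delivers hydride to the face that gives the (8S)-carbinol under reagent control, and no alkene is yet present for borane to attack.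

Step 8
Reactants: 11 (8S)-carbinol
Product: 13 (2R,4S)-4-(tert-butyldimethylsilyloxy)-4-[4-(TBSOCH2)-5-(SiEt3)furan-3-yl]-2-methylbutan-1-ol, via bis-TBS TES ether 12 (not isolated)
Conditions: TBSOTf (1.2 equiv), 2,6-lutidine (1.5 equiv), CH2Cl2, −78 to 0 °C; then MeOH, camphor-10-sulfonic acid (0.5 equiv), 0 °C
Reagents that add atoms: tert-butyldimethylsilyl triflate, CC(C)(C)[Si](C)(C)OS(=O)(=O)C(F)(F)F
Why: Silylation of the hindered carbinol with the silyl triflate is followed by acid-catalysed methanolysis, which distinguishes the primary O–SiEt3 bond from the two O–TBS bonds by their large rate difference, and neither stereocentre takes part.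

Step 9
Reactants: 13 primary alcohol; 14 methacrolein
Product: 16 (2R,4S)-4-(TBSO)-4-[4-(TBSOCH2)-2-(1-hydroxy-2-methylprop-2-enyl)-5-(SiEt3)furan-3-yl]-2-methylbutan-1-ol (both C5 epimers), via dilithio species 15 (not isolated)
Conditions: n-BuLi (2.3 equiv), THF, −78 to −10 °C; then 14, −78 °C; H2O
Reagents that add atoms: none
Why: This is deprotonative α-lithiation of a furan followed by 1,2-addition to an enal: once the alkoxide has formed, C6–H is the only ring hydrogen left so regiochemistry is fixed, the absence of polar additives keeps the C8 silyl group on oxygen, and both C5 epimers are acceptable because step 13 erases that centre.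

Step 10
Reactants: 16 diol
Product: 18 (2R,4S)-4-(TBSO)-4-[4-(TBSOCH2)-2-(1-hydroxy-2-methylprop-2-enyl)-5-(SiEt3)furan-3-yl]-2-methylbutanoic acid, via hydroxy aldehyde 17 (not isolated)
Conditions: TEMPO (0.2 equiv), PhI(OAc)2 (2.5 equiv), MeCN–pH 7 phosphate buffer, 0 °C to rt
Reagents that add atoms: water, O
Why: Oxoammonium (TEMPO/PhI(OAc)2) oxidation in aqueous medium takes the unhindered primary alcohol through the aldehyde hydrate to the acid, the bulky oxidant is slow on the C5 carbinol wedged between a tetrasubstituted furan and an isopropenyl group, and the buffer protects that acid-labile carbinol and C10.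

Step 11
Reactants: 18 seco acid
Product: 20 furan-fused eight-membered lactone (ring C1–O–C5–C6–C7–C8–C9–C10; 8S 10R; isopropenyl on C5; both C5 epimers), via mixed anhydride 19 (not isolated)
Conditions: 2-methyl-6-nitrobenzoic anhydride (MNBA, 1.3 equiv), DMAP (6 equiv), CH2Cl2 (1 mM), slow addition of 18, rt
Reagents that add atoms: none
Why: In this Shiina macrolactonisation at high dilution (8-exo-trig at the acyl carbon) the planar furan holds C5 and C8 cis on C6=C7 and removes transannular hydrogens, which favours closure over oligomerisation, and the room-temperature acyl transfer should leave C10 intact.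

Step 12
Reactants: 20 eight-membered lactone
Product: 21 furan-fused 2-methylene-8-isopropenyloxocane (C1=C2H2 exocyclic; 8S 10R; both C5 epimers)
Conditions: Cp2TiMe2 (2.5 equiv), toluene, 65 °C, dark; filtration through basic Al2O3
Reagents that add atoms: dimethyltitanocene, C[Ti+2]C.c1cc[cH-]c1.c1cc[cH-]c1
Why: In this Petasis methylenation thermally generated Cp2Ti=CH2 converts the lactone carbonyl, the only carbonyl present because the butenolide is masked as the furan, into the exocyclic enol ether without acid or base, so C10 and the labile O–C5 bond persist, and any material that rearranges at this temperature only anticipates step 13.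

Step 13
Reactants: 21 furan-fused 2-methylene-8-isopropenyloxocane
Product: 22 (4Z,8S,10R)-8,13-bis(TBSO)-12-(triethylsilyl)-6,12-epoxygermacra-4,6,11-trien-1-one (furan-fused cyclodec-4-en-1-one)
Conditions: toluene (0.01 M), iPr2NEt (0.1 equiv), base-washed sealed tube, 120 °C
Reagents that add atoms: none
Why: Heating sets off a concerted, suprafacial [3,3]-sigmatropic (Claisen) shift along C2=C1–O–C5–C4=C3, in which the ring O–C5 bond breaks while C2–C3 forms, C1 becomes the ketone and C4=C5 ends up conjugated with the furan. The closest known reaction type is the methylenation–Claisen ring enlargement of lactones that carry a vinyl group on the carbinol carbon, which turns 2-methylene oxacycles into cycloalk-4-enones two atoms larger. The ten-membered carbocycle is therefore closed by ring enlargement and not by end-to-end cyclisation: both reacting termini hang on the eight-membered ring, and the six-atom transition-state array is bridged at C1 and C5 by the five-atom C6–C10 tether. No stereocentre is created; C8 and C10 are spectators, C5 becomes sp2 so both epimers of 21 converge, and the tether holds the C5–C6 bond pseudoaxial, which should give the (Z)-alkene, a geometry that disappears when C4 becomes sp3 in step 15. The step needs periselectivity (the [3,3] path through the isopropenyl group rather than ionisation at the doubly activated C5 with 1,3-recombination, or use of the furan C6=C7 bond as allyl partner) and an intact exocyclic enol ether. An apolar, acid-free medium disfavours ion pairs and migration of the enol ether to C1=C10, and furan aromaticity together with the fully substituted C7 closes the second [3,3] channel.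

Step 14
Reactants: 22 furan-fused cyclodecenone
Product: 25 (4Z,8S,10R)-8,13-bis(TBSO)-6-hydroxy-1-oxogermacra-4,7(11)-dien-12,6-olide (γ-hydroxybutenolide; C6 epimers), via endoperoxide 23 (not isolated), via silyl ester 24 (not isolated)
Conditions: O2, tetraphenylporphyrin (cat.), visible light, CH2Cl2, −78 °C; then H2O–THF, rt
Reagents that add atoms: dioxygen, O=O
Why: In this [4+2] photooxygenation of a 2-silylfuran, singlet oxygen adds across C6/C12 of the electron-rich furan much faster than it engages the trisubstituted alkene, silicon migrates from C12 to peroxide oxygen so that C12 becomes the carboxyl carbon and C6 the ketone, and hydrolysis of the silyl ester closes the pseudo-acid.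

Step 15
Reactants: 25 γ-hydroxybutenolide
Product: 27 (1S,4R,8S,10R)-8,13-bis(TBSO)-1-hydroxy-1,4-epoxygermacra-5,7(11)-dien-12,6-olide, via keto alcohol 26 (not isolated)
Conditions: camphor-10-sulfonic acid (0.1 equiv), THF–H2O 9:1, 0 °C to rt
Reagents that add atoms: water, O
Why: Proposed new method: acid turns the C6 hydroxyl of pseudo-acid 25 into a leaving group, and the resulting cation is delocalised over C6, C5 and the tertiary C4 and supported by the lactone oxygen; water adds at C4 because only that terminus leaves the fully conjugated C5=C6–C7=C11–C12=O dienolide (26), whose tertiary hydroxyl then closes on the transannular C1 ketone as a five-membered hemiketal (5-exo-trig); the closest known reaction types are the acid-catalysed 1,3-transposition of tertiary allylic alcohols (SN1′) and the dehydration of γ-hydroxybutenolides to γ-ylidenebutenolides, neither shown as a transannular cascade on a γ-alkenyl pseudo-acid; all new C–O bonds are reversible under these conditions, so C4 should settle as (4R), the epimer whose bicycle keeps the C8 and C10 substituents on the outside as in the natural series, C1 is forced to (1S) because the six-atom chain can span the oxolane only cis, and the ring allows only the C5=C6 geometry with C4 and C7 cis; loss of the primary silyl ether here would be harmless because step 16 removes it.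

Step 16
Reactants: 27 bridged bis-silyl ether
Product: 28 (1S,4R,8S,10R)-1,8,13-trihydroxy-1,4-epoxygermacra-5,7(11)-dien-12,6-olide
Conditions: HF·pyridine, pyridine, THF, 0 °C to rt, plastic vessel
Reagents that add atoms: none
Why: Fluoride-mediated desilylation in a buffered, base-free medium removes both TBS ethers, leaves hemiketal and ylidene lactone alone, and avoids base-induced relactonisation of O8 onto C12.

Step 17
Reactants: 28 triol
Product: 29 (1S,4R,8S,10R)-13-acetoxy-1,8-dihydroxy-1,4-epoxygermacra-5,7(11)-dien-12,6-olide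
Conditions: Ac2O (1.1 equiv), pyridine, CH2Cl2, −20 to 0 °C
Reagents that add atoms: acetic anhydride, CC(=O)OC(C)=O
Why: This acetylation is chemoselective because, without DMAP and in the cold, the primary allylic C13 hydroxyl reacts far faster than the hindered secondary C8 hydroxyl and the tertiary hemiketal hydroxyl.

Step 18
Reactants: 30 (tert-butyldimethylsilyloxy)acetaldehyde; 31 ethyl 2-(triphenylphosphoranylidene)propanoate
Product: 32 ethyl (E)-4-(tert-butyldimethylsilyloxy)-2-methylbut-2-enoate
Conditions: CH2Cl2, rt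
Reagents that add atoms: none
Why: Wittig olefination with a stabilised α-methyl ylide is reliably (E)-selective for unbranched aldehydes.

Step 19
Reactants: 32 ethyl ester
Product: 34 (E)-4-(tert-butyldimethylsilyloxy)-2-methylbut-2-enoic acid, via lithium carboxylate 33 (not isolated)
Conditions: LiOH, THF–H2O, 0 °C to rt; then 1 M HCl to pH 4, 0 °C
Reagents that add atoms: lithium hydroxide, [Li+].[OH-]
Why: Saponification of an unhindered ethyl ester leaves the primary TBS ether and the alkene geometry unchanged.

Step 20
Reactants: 29 C8 alcohol; 34 protected hydroxytiglic acid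
Product: 36 4′-O-TBS ether of the target, via mixed anhydride 35 (not isolated)
Conditions: MNBA, Et3N, DMAP (cat.), CH2Cl2, rt
Reagents that add atoms: none
Why: Shiina esterification acylates the only reactive hydroxyl left (secondary C8–OH; the tertiary hemiketal OH is inert) with retention at C8, and the tiglate-type (E)-acid has no tendency to isomerise.

Step 21
Reactants: 36 4′-O-TBS ether
Product: 37 target CNP0154520.1
Conditions: HF·pyridine, pyridine, THF, 0 °C
Reagents that add atoms: none
Why: Buffered fluoride desilylation of a primary allylic TBS ether, free of alcohol solvent and base, spares the exchange-prone C13 allylic acetate, both esters and the hemiketal.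

Compound list
1 | furan-3,4-diyldimethanol | OCc1cocc1CO | starting material
2 | 3,4-bis[(triethylsilyloxy)methyl]furan | CC[Si](CC)(CC)OCc1cocc1CO[Si](CC)(CC)CC | intermediate
3 | lithium {2-(triethylsilyl)-4-[(triethylsilyloxy)methyl]furan-3-yl}methanolate | [Li+].[O-]Cc1c(CO[Si](CC)(CC)CC)coc1[Si](CC)(CC)CC | intermediate
4 | 3-[(tert-butyldimethylsilyloxy)methyl]-2-(triethylsilyl)-4-[(triethylsilyloxy)methyl]furan | CC[Si](CC)(CC)OCc1coc([Si](CC)(CC)CC)c1CO[Si](C)(C)C(C)(C)C | intermediate
5 | 4-[(tert-butyldimethylsilyloxy)methyl]-5-(triethylsilyl)furan-3-carbaldehyde | O=Cc1coc([Si](CC)(CC)CC)c1CO[Si](C)(C)C(C)(C)C | intermediate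
6 | (S)-3-bromo-2-methylpropan-1-ol | OC[C@H](C)CBr | starting material
7 | (S)-(3-bromo-2-methylpropoxy)triethylsilane | CC[Si](CC)(CC)OC[C@H](C)CBr | intermediate
8 | (S)-[2-methyl-3-(triethylsilyloxy)propyl]magnesium bromide | CC[Si](CC)(CC)OC[C@H](C)C[Mg]Br | intermediate
9 | (3R)-1-[4-(TBSOCH2)-5-(SiEt3)furan-3-yl]-3-methyl-4-(triethylsilyloxy)butan-1-ol, both C8 epimers | CC[Si](CC)(CC)OC[C@H](C)CC(O)c1coc([Si](CC)(CC)CC)c1CO[Si](C)(C)C(C)(C)C | intermediate
10 | (3R)-1-[4-(TBSOCH2)-5-(SiEt3)furan-3-yl]-3-methyl-4-(triethylsilyloxy)butan-1-one | CC[Si](CC)(CC)OC[C@H](C)CC(=O)c1coc([Si](CC)(CC)CC)c1CO[Si](C)(C)C(C)(C)C | intermediate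
11 | (1S,3R)-1-[4-(TBSOCH2)-5-(SiEt3)furan-3-yl]-3-methyl-4-(triethylsilyloxy)butan-1-ol | CC[Si](CC)(CC)OC[C@H](C)C[C@H](O)c1coc([Si](CC)(CC)CC)c1CO[Si](C)(C)C(C)(C)C | intermediate
12 | C8 TBS ether of 11 (C1–OSiEt3 still in place) | CC[Si](CC)(CC)OC[C@H](C)C[C@H](O[Si](C)(C)C(C)(C)C)c1coc([Si](CC)(CC)CC)c1CO[Si](C)(C)C(C)(C)C | intermediate
13 | (2R,4S)-4-(TBSO)-4-[4-(TBSOCH2)-5-(SiEt3)furan-3-yl]-2-methylbutan-1-ol | OC[C@H](C)C[C@H](O[Si](C)(C)C(C)(C)C)c1coc([Si](CC)(CC)CC)c1CO[Si](C)(C)C(C)(C)C | intermediate
14 | methacrolein | C=C(C)C=O | starting material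
15 | O,C6-dilithio derivative of 13 | [Li]OC[C@H](C)C[C@H](O[Si](C)(C)C(C)(C)C)c1c([Li])oc([Si](CC)(CC)CC)c1CO[Si](C)(C)C(C)(C)C | intermediate
16 | (2R,4S)-4-(TBSO)-4-[4-(TBSOCH2)-2-(1-hydroxy-2-methylprop-2-enyl)-5-(SiEt3)furan-3-yl]-2-methylbutan-1-ol, both C5 epimers | OC[C@H](C)C[C@H](O[Si](C)(C)C(C)(C)C)c1c(C(O)C(C)=C)oc([Si](CC)(CC)CC)c1CO[Si](C)(C)C(C)(C)C | intermediate
17 | C1 aldehyde corresponding to 16 | O=C[C@H](C)C[C@H](O[Si](C)(C)C(C)(C)C)c1c(C(O)C(C)=C)oc([Si](CC)(CC)CC)c1CO[Si](C)(C)C(C)(C)C | intermediate
18 | seco acid, (2R,4S)-butanoic acid corresponding to 16 | OC(=O)[C@H](C)C[C@H](O[Si](C)(C)C(C)(C)C)c1c(C(O)C(C)=C)oc([Si](CC)(CC)CC)c1CO[Si](C)(C)C(C)(C)C | intermediate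
19 | mixed anhydride of 18 with 2-methyl-6-nitrobenzoic acid | Cc1cccc([N+](=O)[O-])c1C(=O)OC(=O)[C@H](C)C[C@H](O[Si](C)(C)C(C)(C)C)c1c(C(O)C(C)=C)oc([Si](CC)(CC)CC)c1CO[Si](C)(C)C(C)(C)C | intermediate
20 | furan-fused eight-membered lactone (C1(=O)–O–C5), 8S,10R, both C5 epimers | C[C@@H]1C[C@H](O[Si](C)(C)C(C)(C)C)c2c(CO[Si](C)(C)C(C)(C)C)c([Si](CC)(CC)CC)oc2C(C(C)=C)OC1=O | intermediate
21 | furan-fused 2-methylene-8-isopropenyloxocane, 8S,10R, both C5 epimers | C[C@@H]1C[C@H](O[Si](C)(C)C(C)(C)C)c2c(CO[Si](C)(C)C(C)(C)C)c([Si](CC)(CC)CC)oc2C(C(C)=C)OC1=C | intermediate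
22 | (4Z,8S,10R)-8,13-bis(TBSO)-12-(triethylsilyl)-6,12-epoxygermacra-4,6,11-trien-1-one | C[C@@H]1C[C@H](O[Si](C)(C)C(C)(C)C)c2c(CO[Si](C)(C)C(C)(C)C)c([Si](CC)(CC)CC)oc2/C=C(C)\CCC1=O | intermediate
23 | C6,C12-endoperoxide of 22 | C[C@@H]1C[C@H](O[Si](C)(C)C(C)(C)C)C2=C(CO[Si](C)(C)C(C)(C)C)C3([Si](CC)(CC)CC)OOC2(O3)/C=C(C)\CCC1=O | intermediate
24 | triethylsilyl (7Z)-1,6-dioxogermacra-4,7(11)-dien-12-oate | C[C@@H]1C[C@H](O[Si](C)(C)C(C)(C)C)/C(=C(\CO[Si](C)(C)C(C)(C)C)C(=O)O[Si](CC)(CC)CC)C(=O)/C=C(C)\CCC1=O | intermediate
25 | (4Z,8S,10R)-8,13-bis(TBSO)-6-hydroxy-1-oxogermacra-4,7(11)-dien-12,6-olide, C6 epimers | C[C@@H]1C[C@H](O[Si](C)(C)C(C)(C)C)C2=C(CO[Si](C)(C)C(C)(C)C)C(=O)OC2(O)/C=C(C)\CCC1=O | intermediate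
26 | (4R,8S,10R)-8,13-bis(TBSO)-4-hydroxy-1-oxogermacra-5,7(11)-dien-12,6-olide | CC(C)(C)[Si](C)(C)OCC1=C2/C(=C\[C@@](O)(C)CCC(=O)[C@H](C)C[C@@H]2O[Si](C)(C)C(C)(C)C)OC1=O | intermediate
27 | (1S,4R,8S,10R)-8,13-bis(TBSO)-1-hydroxy-1,4-epoxygermacra-5,7(11)-dien-12,6-olide | CC(C)(C)[Si](C)(C)OCC1=C2/C(=C\[C@@]3(C)CC[C@](O)(O3)[C@H](C)C[C@@H]2O[Si](C)(C)C(C)(C)C)OC1=O | intermediate
28 | (1S,4R,8S,10R)-1,8,13-trihydroxy-1,4-epoxygermacra-5,7(11)-dien-12,6-olide | OCC1=C2/C(=C\[C@@]3(C)CC[C@](O)(O3)[C@H](C)C[C@@H]2O)OC1=O | intermediate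
29 | 13-O-acetate of 28 | CC(=O)OCC1=C2/C(=C\[C@@]3(C)CC[C@](O)(O3)[C@H](C)C[C@@H]2O)OC1=O | intermediate
30 | (tert-butyldimethylsilyloxy)acetaldehyde | CC(C)(C)[Si](C)(C)OCC=O | starting material
31 | ethyl 2-(triphenylphosphoranylidene)propanoate | CCOC(=O)C(C)=P(c1ccccc1)(c1ccccc1)c1ccccc1 | starting material
32 | ethyl (E)-4-(tert-butyldimethylsilyloxy)-2-methylbut-2-enoate | CCOC(=O)/C(C)=C/CO[Si](C)(C)C(C)(C)C | intermediate
33 | lithium (E)-4-(tert-butyldimethylsilyloxy)-2-methylbut-2-enoate | [Li+].[O-]C(=O)/C(C)=C/CO[Si](C)(C)C(C)(C)C | intermediate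
34 | (E)-4-(tert-butyldimethylsilyloxy)-2-methylbut-2-enoic acid | OC(=O)/C(C)=C/CO[Si](C)(C)C(C)(C)C | intermediate
35 | mixed anhydride of 34 with 2-methyl-6-nitrobenzoic acid | Cc1cccc([N+](=O)[O-])c1C(=O)OC(=O)/C(C)=C/CO[Si](C)(C)C(C)(C)C | intermediate
36 | 4′-O-TBS ether of the target | CC(=O)OCC1=C2/C(=C\[C@@]3(C)CC[C@](O)(O3)[C@H](C)C[C@@H]2OC(=O)/C(C)=C/CO[Si](C)(C)C(C)(C)C)OC1=O | intermediate
37 | CNP0154520.1, (1S,4R,8S,10R)-13-acetoxy-1-hydroxy-8-[(E)-4-hydroxy-2-methylbut-2-enoyloxy]-1,4-epoxygermacra-5,7(11)-dien-12,6-olide | CC(=O)OCC1=C2/C(=C\[C@@]3(C)CC[C@](O)(O3)[C@H](C)C[C@@H]2OC(=O)/C(C)=C/CO)OC1=O | target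

Total step count: 21. Longest linear sequence: 18 steps (steps 1–3, 5–17, 20 and 21, from 1).

Steps most likely to fail

Step 15.
- What may go wrong: the cation may lose a proton from C3 or from the C4 methyl group faster than it is hydrated. Water may add to the wrong face of C4. Long exposure to acid may enolise C1 and erode C10. Early loss of the C8 silyl ether may let O8 relactonise onto C12.
- Fallback (known chemistry only): it sets out from 22 and brings in the C4 oxygen before the furan is oxidised. Upjohn dihydroxylation (OsO4 cat., NMO, acetone–H2O) of C4=C5, the only non-aromatic alkene, gives a syn diol. Its tertiary hydroxyl closes on the C1 ketone to the bridged hemiketal diol F1. Ac2O, pyridine and DMAP acetylate only the secondary C5 hydroxyl and give the C5 acetate F2. Peracetic acid with NaOAc in CH2Cl2 oxidises the 2-silylfuran to the C6–H butenolide F3. DBU in CH2Cl2 then removes the C5 acetate by vinylogous E1cB elimination, which creates C5=C6 and comes back to the route at 27.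

Step 13.
- What may go wrong: the doubly activated O–C5 bond may ionise and recombine in a 1,3 sense. The enol ether may migrate into the ring. One C5 epimer may be unable to reach the bridged transition state.
- Fallback: it sets out from seco acid 18 and makes the same C2–C3 bond in a decarboxylative, metal-catalysed way. Meldrum's acid, EDC and DMAP give the acyl Meldrum's acid F4. Thermolysis in dilute refluxing toluene generates an acylketene that the C5 hydroxyl traps as the ten-membered β-keto lactone F5. Pd(PPh3)4 (zerovalent palladium) in THF ionises the allylic ester. After decarboxylation the C2 enolate attacks the unsubstituted C3 terminus of the π-allyl unit (the catalysed form of the Carroll rearrangement). This comes back to the route at 22.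

Step 11.
- What may go wrong: oligomerisation may outrun closure of the strained eight-membered ring. Acyl transfer to the hindered C5 carbinol may be slow. C10 may epimerise in the activated acyl species.
- Fallback: it sets out from 18 and comes back at 20, and it closes the other C–O bond. In a Mitsunobu lactonisation (PPh3, DIAD, toluene, high dilution, 0 °C) the carbinol is activated instead of the acid, and the carboxylate displaces at C5. C10 is then never adjacent to an activated acyl group. Inversion or scrambling at C5 is harmless because that centre becomes sp2 in step 13. This fallback makes no new compound (F0).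

Further compounds
F1 | step 15 | furan-fused (1S,4R)-1,4-epoxy hemiketal with free C5 hydroxyl (syn diol adduct of 22 after ring closure) | C[C@@H]1C[C@H](O[Si](C)(C)C(C)(C)C)c2c(CO[Si](C)(C)C(C)(C)C)c([Si](CC)(CC)CC)oc2[C@H](O)[C@@]3(C)CC[C@]1(O)O3
F2 | step 15 | C5 acetate of F1 | C[C@@H]1C[C@H](O[Si](C)(C)C(C)(C)C)c2c(CO[Si](C)(C)C(C)(C)C)c([Si](CC)(CC)CC)oc2[C@H](OC(C)=O)[C@@]3(C)CC[C@]1(O)O3
F3 | step 15 | 5-acetoxy-6-H butenolide (7(11)-en-12,6-olide, C6 epimers) | C[C@@H]1C[C@H](O[Si](C)(C)C(C)(C)C)C2=C(CO[Si](C)(C)C(C)(C)C)C(=O)OC2[C@H](OC(C)=O)[C@@]3(C)CC[C@]1(O)O3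
F4 | step 13 | acyl Meldrum's acid of 18 | CC1(C)OC(=O)C(C(=O)[C@H](C)C[C@H](O[Si](C)(C)C(C)(C)C)c2c(C(O)C(C)=C)oc([Si](CC)(CC)CC)c2CO[Si](C)(C)C(C)(C)C)C(=O)O1
F5 | step 13 | furan-fused ten-membered β-keto lactone (C5–O–C(=O)–C2H2–C1(=O)) | C[C@@H]1C[C@H](O[Si](C)(C)C(C)(C)C)c2c(CO[Si](C)(C)C(C)(C)C)c([Si](CC)(CC)CC)oc2C(C(C)=C)OC(=O)CC1=O
F0 | step 11 | none | none
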